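**Retrosynthetic overview**
1. The C15 ester is cut to an allylic alcohol and an ω‑silyloxy C32 acid, the acid coming from two C16 halves joined by a copper‑catalysed Grignard coupling.
2. The (13E)‑C13=C14–C15–OH unit comes from a terminal alkyne (methylalumination, then formaldehyde), and C17 from carbonylation of the C7=C8 enol triflate of a C8 ketone.
3. Key disconnection: C5–C10 and C6–C7 are made together by an auxiliary‑controlled intramolecular Diels–Alder reaction of an acyclic (2E,8E)‑undeca‑2,8,10‑trienoyl imide, so rings A and B close in the same step (ring A through the tether, ring B as the cycloaddition ring).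
4. Enabling feature: ring B (C5–C6–C7–C8–C9–C10) is a cyclohexene retron once the sp2 carbon C8 that carries C17 is read as a ketone and then as an enol ether, C8(OSi)=C9, which gives the diene C7=C8–C9=C10 plus the alkene C5=C6. The chain C1–C3 with the quaternary C4 ties C10 to C5, and a removable acyl group on C6 activates and steers the alkene.
5. The triene is assembled from acetylacetone, a silylated homopropargyl bromide, 2,2‑dimethylpent‑4‑enal and malonic acid by enol triflate formation and B‑alkyl Suzuki–Miyaura coupling.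

Key step: step 7

Assumption: the acyl chain is read as 32‑hydroxydotriacontanoyl (31 CH2), and the diterpene carbons are referred to by labdane numbering (C1–C20; the target is the ent‑labdane, 5R,9S,10R).

**Step 1**
Reactants: 1 pentane‑2,4‑dione; 2 (4‑bromobut‑1‑yn‑1‑yl)trimethylsilane
Product: 3 3‑[4‑(trimethylsilyl)but‑3‑yn‑1‑yl]pentane‑2,4‑dione
Conditions: K2CO3, NaI (cat.), acetone, reflux
Reagents that add atoms: none
Why: C‑alkylation (SN2) of the soft acetylacetonate by the primary bromide under weakly basic, aprotic conditions should leave the C–Si bond intact; the central carbon becomes C9 and the two acetyl groups become C7/C8 and C10/C20.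

**Step 2**
Reactants: 3 3‑[4‑(trimethylsilyl)but‑3‑yn‑1‑yl]pentane‑2,4‑dione
Product: 4 (2E)‑4‑oxo‑3‑[4‑(trimethylsilyl)but‑3‑yn‑1‑yl]pent‑2‑en‑2‑yl trifluoromethanesulfonate
Conditions: Tf2O, aq. Me4NOH, hexanes/toluene, 0–5 °C
Reagents that add atoms: trifluoromethanesulfonic anhydride, O=S(=O)(OS(=O)(=O)C(F)(F)F)C(F)(F)F
Why: stereoselective enol triflate formation from the non‑chelated tetramethylammonium diketonate should place the triflate anti to the remaining acetyl group (dipole‑minimised enolate), the two carbonyls being equivalent so that no regiochemical issue arises, and any (Z)‑isomer would be removed by chromatography.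

**Step 3**
Reactants: 5 2,2‑dimethylpent‑4‑enal; 6 malonic acid
Product: 7 (2E)‑4,4‑dimethylhepta‑2,6‑dienoic acid
Conditions: pyridine, piperidine (cat.), 90 °C
Reagents that add atoms: none
Why: the Doebner modification of the Knoevenagel condensation, with decarboxylation, should give the (E)‑acid from the non‑enolisable neopentyl aldehyde.

**Step 4**
Reactants: 7 (2E)‑4,4‑dimethylhepta‑2,6‑dienoic acid; 8 (4R)‑4‑benzyl‑1,3‑oxazolidin‑2‑one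
Product: 10 (4R)‑4‑benzyl‑3‑[(2E)‑4,4‑dimethylhepta‑2,6‑dienoyl]‑1,3‑oxazolidin‑2‑one, via mixed pivalic anhydride 9 (not isolated)
Conditions: t‑BuCOCl, Et3N, THF, −20 °C; then 8, LiCl, −20 → 23 °C
Reagents that add atoms: none
Why: N‑acylation of the oxazolidinone through the mixed anhydride (LiCl‑assisted) installs the chiral controller without touching the (E)‑alkene.

**Step 5**
Reactants: 10 (4R)‑4‑benzyl‑3‑[(2E)‑4,4‑dimethylhepta‑2,6‑dienoyl]‑1,3‑oxazolidin‑2‑one; 4 (2E)‑4‑oxo‑3‑[4‑(trimethylsilyl)but‑3‑yn‑1‑yl]pent‑2‑en‑2‑yl trifluoromethanesulfonate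
Product: 12 (4R)‑4‑benzyl‑3‑{(2E,8E)‑4,4,8‑trimethyl‑10‑oxo‑9‑[4‑(trimethylsilyl)but‑3‑yn‑1‑yl]undeca‑2,8‑dienoyl}‑1,3‑oxazolidin‑2‑one, via B‑alkyl‑9‑borabicyclononane 11 (not isolated)
Conditions: 9‑BBN‑H, THF, 0 → 23 °C; then 4, PdCl2(dppf) (5 mol%), AsPh3, Cs2CO3, DMF/THF/H2O, 23 °C
Reagents that add atoms: none
Why: chemoselective anti‑Markovnikov hydroboration of the terminal alkene followed by B‑alkyl Suzuki–Miyaura coupling, which proceeds with retention at the vinyl triflate, should form the C1–C10 bond with C1 trans to the acetyl group.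

**Step 6**
Reactants: 12 (4R)‑4‑benzyl‑3‑{(2E,8E)‑4,4,8‑trimethyl‑10‑oxo‑9‑[4‑(trimethylsilyl)but‑3‑yn‑1‑yl]undeca‑2,8‑dienoyl}‑1,3‑oxazolidin‑2‑one
Product: 13 (4R)‑4‑benzyl‑3‑{(2E,8E)‑10‑[(tert‑butyldimethylsilyl)oxy]‑4,4,8‑trimethyl‑9‑[4‑(trimethylsilyl)but‑3‑yn‑1‑yl]undeca‑2,8,10‑trienoyl}‑1,3‑oxazolidin‑2‑one
Conditions: TBSOTf, Et3N, CH2Cl2, −78 → 0 °C
Reagents that add atoms: tert‑butyldimethylsilyl trifluoromethanesulfonate, CC(C)(C)[Si](C)(C)OS(=O)(=O)C(F)(F)F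
Why: soft enolisation and O‑silylation at the α′‑methyl group gives the cross‑conjugated 2‑silyloxydiene with the C9=C10 geometry untouched, and the enoyl imide has no enolisable hydrogen because C4 is quaternary.

**Step 7**
Reactants: 13 (4R)‑4‑benzyl‑3‑{(2E,8E)‑10‑[(tert‑butyldimethylsilyl)oxy]‑4,4,8‑trimethyl‑9‑[4‑(trimethylsilyl)but‑3‑yn‑1‑yl]undeca‑2,8,10‑trienoyl}‑1,3‑oxazolidin‑2‑one
Product: 15 (4R)‑4‑benzyl‑3‑{[(1R,4S,4aR,8aR)‑4a,8,8‑trimethyl‑3‑oxo‑4‑[4‑(trimethylsilyl)but‑3‑yn‑1‑yl]decahydronaphthalen‑1‑yl]carbonyl}‑1,3‑oxazolidin‑2‑one, via silyl enol ether cycloadduct 14 (not isolated)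
Conditions: Me2AlCl (1.5 equiv), CH2Cl2 (0.01 M), −30 → 0 °C; then 1 M HCl, THF, 23 °C
Reagents that add atoms: none
Why: Me2AlCl turns the imide into a cationic two‑point dimethylaluminium chelate (s‑cis enoyl) whose C5=C6 bond adds across the tethered 2‑silyloxydiene C7=C8–C9=C10 in an asynchronous [4+2] cycloaddition in which the internal bond C5–C10 leads and C6–C7 follows; the closest known reaction type is the Lewis‑acid‑promoted, oxazolidinone‑controlled intramolecular Diels–Alder reaction of (E)‑undeca‑2,8,10‑trienoyl imides to trans‑fused octalins. Ring A is closed by the C5–C10 bond alone (the chain C1–C3 plus C4 is the tether, six‑membered, tether exo) and ring B is the cycloaddition ring, closed by C5–C10 and C6–C7 together with the carbonyl endo. C5 is set by the auxiliary, since the diene should add to the enoyl face opposite the (4R)‑benzyl group of the chelate (5R); C10 follows from the endo transition state together with the (8E) diene geometry (C1 outside, C20 inside), which places 5‑H and 10‑CH3 anti (trans fusion, 10R); C6 follows from the (2E) alkene and is destroyed later. C9 is set in the hydrolysis, where C‑protonation anti to the axial C20 and acid‑mediated equilibration both favour the equatorial side chain (9S). The step needs periselectivity over ene and Mukaiyama–Michael pathways and a tether‑imposed regiochemistry (C10 to the β‑carbon C5, although the silyloxy group polarises the diene toward C7): bonding of C7 to C5 would need a nine‑membered ring, the quaternary C4 blocks γ‑enolisation, and the silyl enol ether of the adduct fixes the new double bond as C8=C9 for unmasking of the C8 ketone.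

**Step 8**
Reactants: 15 (4R)‑4‑benzyl‑3‑{[(1R,4S,4aR,8aR)‑4a,8,8‑trimethyl‑3‑oxo‑4‑[4‑(trimethylsilyl)but‑3‑yn‑1‑yl]decahydronaphthalen‑1‑yl]carbonyl}‑1,3‑oxazolidin‑2‑one
Product: 16 (1R,4S,4aR,8aR)‑4a,8,8‑trimethyl‑3‑oxo‑4‑[4‑(trimethylsilyl)but‑3‑yn‑1‑yl]decahydronaphthalene‑1‑carboxylic acid
Conditions: LiOH, H2O2, THF/H2O, 0 °C; Na2SO3; then 1 M HCl to pH 3
Reagents that add atoms: hydrogen peroxide, OO
Why: hydroperoxide‑mediated imide hydrolysis attacks the exocyclic carbonyl selectively, releases the auxiliary for recovery, and at 0 °C should spare the alkynylsilane while keeping C9 at its thermodynamic configuration.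

**Step 9**
Reactants: 16 (1R,4S,4aR,8aR)‑4a,8,8‑trimethyl‑3‑oxo‑4‑[4‑(trimethylsilyl)but‑3‑yn‑1‑yl]decahydronaphthalene‑1‑carboxylic acid
Product: 17 (1S,4aR,8aR)‑5,5,8a‑trimethyl‑1‑[4‑(trimethylsilyl)but‑3‑yn‑1‑yl]octahydronaphthalen‑2(1H)‑one
Conditions: 9‑mesityl‑10‑phenylacridinium tetrafluoroborate (5 mol%), PhSSPh (10 mol%), i‑Pr2NEt (20 mol%), CF3CH2OH, 450 nm LEDs, 23 °C
Reagents that add atoms: none
Why: photoredox hydrodecarboxylation (carboxylate oxidation, loss of CO2, hydrogen‑atom transfer from thiophenol to the secondary C6 radical) removes the activating group and leaves C6 as CH2, with no stereocentre affected.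

**Step 10**
Reactants: 17 (1S,4aR,8aR)‑5,5,8a‑trimethyl‑1‑[4‑(trimethylsilyl)but‑3‑yn‑1‑yl]octahydronaphthalen‑2(1H)‑one
Product: 18 (1S,4aR,8aR)‑5,5,8a‑trimethyl‑1‑[4‑(trimethylsilyl)but‑3‑yn‑1‑yl]‑1,4,4a,5,6,7,8,8a‑octahydronaphthalen‑2‑yl trifluoromethanesulfonate
Conditions: KN(SiMe3)2, THF, −78 °C; PhNTf2, −78 → 0 °C
Reagents that add atoms: N‑phenylbis(trifluoromethanesulfonimide), O=S(=O)(N(c1ccccc1)S(=O)(=O)C(F)(F)F)C(F)(F)F
Why: kinetic enolate formation at the unhindered C7 methylene (C9 is tertiary and next to the quaternary C10) and O‑triflation should give the C7=C8 enol triflate without touching C9.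

**Step 11**
Reactants: 18 (1S,4aR,8aR)‑5,5,8a‑trimethyl‑1‑[4‑(trimethylsilyl)but‑3‑yn‑1‑yl]‑1,4,4a,5,6,7,8,8a‑octahydronaphthalen‑2‑yl trifluoromethanesulfonate
Product: 19 methyl (1S,4aR,8aR)‑5,5,8a‑trimethyl‑1‑[4‑(trimethylsilyl)but‑3‑yn‑1‑yl]‑1,4,4a,5,6,7,8,8a‑octahydronaphthalene‑2‑carboxylate
Conditions: Pd(OAc)2 (5 mol%), PPh3, CO (1 atm), Et3N, MeOH/DMF, 50 °C
Reagents that add atoms: carbon monoxide, [C-]#[O+]; methanol, CO
Why: palladium‑catalysed methoxycarbonylation of the enol triflate introduces C17 at the ester oxidation level with the double bond fixed at C7=C8.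

**Step 12**
Reactants: 19 methyl (1S,4aR,8aR)‑5,5,8a‑trimethyl‑1‑[4‑(trimethylsilyl)but‑3‑yn‑1‑yl]‑1,4,4a,5,6,7,8,8a‑octahydronaphthalene‑2‑carboxylate
Product: 20 {(1S,4aR,8aR)‑5,5,8a‑trimethyl‑1‑[4‑(trimethylsilyl)but‑3‑yn‑1‑yl]‑1,4,4a,5,6,7,8,8a‑octahydronaphthalen‑2‑yl}methanol
Conditions: i‑Bu2AlH, CH2Cl2, −78 → 0 °C; aq. Rochelle salt
Reagents that add atoms: none
Why: 1,2‑reduction of the conjugated ester by the aluminium hydride gives the C17 allylic alcohol without conjugate reduction.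

**Step 13**
Reactants: 20 {(1S,4aR,8aR)‑5,5,8a‑trimethyl‑1‑[4‑(trimethylsilyl)but‑3‑yn‑1‑yl]‑1,4,4a,5,6,7,8,8a‑octahydronaphthalen‑2‑yl}methanol
Product: 21 tert‑butyl({(1S,4aR,8aR)‑5,5,8a‑trimethyl‑1‑[4‑(trimethylsilyl)but‑3‑yn‑1‑yl]‑1,4,4a,5,6,7,8,8a‑octahydronaphthalen‑2‑yl}methoxy)dimethylsilane
Conditions: TBSCl, imidazole, CH2Cl2, 23 °C
Reagents that add atoms: tert‑butyldimethylsilyl chloride, CC(C)(C)[Si](C)(C)Cl
Why: O‑silylation protects the C17 hydroxyl so that only the C15 hydroxyl made later is free for acylation.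

**Step 14**
Reactants: 21 tert‑butyl({(1S,4aR,8aR)‑5,5,8a‑trimethyl‑1‑[4‑(trimethylsilyl)but‑3‑yn‑1‑yl]‑1,4,4a,5,6,7,8,8a‑octahydronaphthalen‑2‑yl}methoxy)dimethylsilane
Product: 22 {[(1S,4aR,8aR)‑1‑(but‑3‑yn‑1‑yl)‑5,5,8a‑trimethyl‑1,4,4a,5,6,7,8,8a‑octahydronaphthalen‑2‑yl]methoxy}(tert‑butyl)dimethylsilane
Conditions: K2CO3 (0.3 equiv), MeOH/THF, 23 °C
Reagents that add atoms: none
Why: methoxide‑mediated protodesilylation cleaves only the C(sp)–Si bond and leaves the primary silyl ether in place.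

**Step 15**
Reactants: 22 {[(1S,4aR,8aR)‑1‑(but‑3‑yn‑1‑yl)‑5,5,8a‑trimethyl‑1,4,4a,5,6,7,8,8a‑octahydronaphthalen‑2‑yl]methoxy}(tert‑butyl)dimethylsilane
Product: 25 (2E)‑5‑[(1S,4aR,8aR)‑2‑{[(tert‑butyldimethylsilyl)oxy]methyl}‑5,5,8a‑trimethyl‑1,4,4a,5,6,7,8,8a‑octahydronaphthalen‑1‑yl]‑3‑methylpent‑2‑en‑1‑ol, via alkenylalane 23 (not isolated), via lithium alkenylaluminate 24 (not isolated)
Conditions: Me3Al, (C5H5)2ZrCl2 (0.25 equiv), CH2Cl2, 0 → 23 °C; volatiles removed; THF, n‑BuLi, −78 → 0 °C; (CH2O)n, 23 °C; aq. NH4Cl/Rochelle salt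
Reagents that add atoms: trimethylaluminium, C[Al](C)C; formaldehyde (as paraformaldehyde), C=O
Why: zirconium‑catalysed syn‑methylalumination of the terminal alkyne (carboalumination) followed by capture of the derived aluminate with formaldehyde, with retention, should give the (E)‑trisubstituted allylic alcohol stereospecifically.

**Step 16**
Reactants: 26 16‑bromohexadecan‑1‑ol
Product: 27 [(16‑bromohexadecyl)oxy](tert‑butyl)dimethylsilane
Conditions: TBSCl, imidazole, DMF, 23 °C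
Reagents that add atoms: tert‑butyldimethylsilyl chloride, CC(C)(C)[Si](C)(C)Cl
Why: O‑silylation masks the hydroxyl so that the bromide can be converted into a Grignard reagent.

**Step 17**
Reactants: 27 [(16‑bromohexadecyl)oxy](tert‑butyl)dimethylsilane; 28 16‑bromohexadecanoic acid
Product: 31 32‑[(tert‑butyldimethylsilyl)oxy]dotriacontanoic acid, via Grignard reagent 29 (not isolated), via chloromagnesium carboxylate 30 (not isolated)
Conditions: 27, Mg, THF, 45 °C; separately 28, MeMgCl (1.0 equiv), THF, −20 °C; combined with Li2CuCl4 (3 mol%), −20 → 23 °C; aq. citric acid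
Reagents that add atoms: none
Why: copper‑catalysed sp3–sp3 cross‑coupling of the Grignard reagent with the primary bromide, the acid being protected in situ as its magnesium carboxylate, joins the two C16 halves into the C32 chain.

**Step 18**
Reactants: 25 (2E)‑5‑[(1S,4aR,8aR)‑2‑{[(tert‑butyldimethylsilyl)oxy]methyl}‑5,5,8a‑trimethyl‑1,4,4a,5,6,7,8,8a‑octahydronaphthalen‑1‑yl]‑3‑methylpent‑2‑en‑1‑ol; 31 32‑[(tert‑butyldimethylsilyl)oxy]dotriacontanoic acid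
Product: 32 (2E)‑5‑[(1S,4aR,8aR)‑2‑{[(tert‑butyldimethylsilyl)oxy]methyl}‑5,5,8a‑trimethyl‑1,4,4a,5,6,7,8,8a‑octahydronaphthalen‑1‑yl]‑3‑methylpent‑2‑en‑1‑yl 32‑[(tert‑butyldimethylsilyl)oxy]dotriacontanoate
Conditions: i‑PrN=C=N‑i‑Pr, DMAP (cat.), CH2Cl2, 30 °C
Reagents that add atoms: none
Why: Steglich esterification acylates the only free hydroxyl (C15) under neutral conditions that do not ionise the allylic system.

**Step 19**
Reactants: 32 (2E)‑5‑[(1S,4aR,8aR)‑2‑{[(tert‑butyldimethylsilyl)oxy]methyl}‑5,5,8a‑trimethyl‑1,4,4a,5,6,7,8,8a‑octahydronaphthalen‑1‑yl]‑3‑methylpent‑2‑en‑1‑yl 32‑[(tert‑butyldimethylsilyl)oxy]dotriacontanoate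
Product: 33 (2E)‑5‑[(1S,4aR,8aR)‑2‑(hydroxymethyl)‑5,5,8a‑trimethyl‑1,4,4a,5,6,7,8,8a‑octahydronaphthalen‑1‑yl]‑3‑methylpent‑2‑en‑1‑yl 32‑hydroxydotriacontanoate (CNP0264179.1)
Conditions: HF·pyridine, pyridine/THF, 0 → 23 °C
Reagents that add atoms: none
Why: buffered fluoride desilylation should remove both primary silyl ethers without ester cleavage or acyl migration.

**Compound list**
1 | pentane‑2,4‑dione | CC(=O)CC(C)=O | starting material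
2 | (4‑bromobut‑1‑yn‑1‑yl)trimethylsilane | C[Si](C)(C)C#CCCBr | starting material
3 | 3‑[4‑(trimethylsilyl)but‑3‑yn‑1‑yl]pentane‑2,4‑dione | CC(=O)C(CCC#C[Si](C)(C)C)C(C)=O | intermediate
4 | (2E)‑4‑oxo‑3‑[4‑(trimethylsilyl)but‑3‑yn‑1‑yl]pent‑2‑en‑2‑yl trifluoromethanesulfonate | C/C(OS(=O)(=O)C(F)(F)F)=C(/CCC#C[Si](C)(C)C)C(C)=O | intermediate
5 | 2,2‑dimethylpent‑4‑enal | C=CCC(C)(C)C=O | starting material
6 | malonic acid | OC(=O)CC(O)=O | starting material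
7 | (2E)‑4,4‑dimethylhepta‑2,6‑dienoic acid | C=CCC(C)(C)/C=C/C(O)=O | intermediate
8 | (4R)‑4‑benzyl‑1,3‑oxazolidin‑2‑one | O=C1N[C@H](Cc2ccccc2)CO1 | starting material
9 | (2E)‑4,4‑dimethylhepta‑2,6‑dienoic 2,2‑dimethylpropanoic anhydride | C=CCC(C)(C)/C=C/C(=O)OC(=O)C(C)(C)C | intermediate
10 | (4R)‑4‑benzyl‑3‑[(2E)‑4,4‑dimethylhepta‑2,6‑dienoyl]‑1,3‑oxazolidin‑2‑one | C=CCC(C)(C)/C=C/C(=O)N1[C@H](Cc2ccccc2)COC1=O | intermediate
11 | (4R)‑4‑benzyl‑3‑[(2E)‑7‑(9‑borabicyclo[3.3.1]nonan‑9‑yl)‑4,4‑dimethylhept‑2‑enoyl]‑1,3‑oxazolidin‑2‑one | O=C(/C=C/C(C)(C)CCCB1C2CCCC1CCC2)N1[C@H](Cc2ccccc2)COC1=O | intermediate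
12 | (4R)‑4‑benzyl‑3‑{(2E,8E)‑4,4,8‑trimethyl‑10‑oxo‑9‑[4‑(trimethylsilyl)but‑3‑yn‑1‑yl]undeca‑2,8‑dienoyl}‑1,3‑oxazolidin‑2‑one | CC(=O)/C(CCC#C[Si](C)(C)C)=C(\C)CCCC(C)(C)/C=C/C(=O)N1[C@H](Cc2ccccc2)COC1=O | intermediate
13 | (4R)‑4‑benzyl‑3‑{(2E,8E)‑10‑[(tert‑butyldimethylsilyl)oxy]‑4,4,8‑trimethyl‑9‑[4‑(trimethylsilyl)but‑3‑yn‑1‑yl]undeca‑2,8,10‑trienoyl}‑1,3‑oxazolidin‑2‑one | C=C(O[Si](C)(C)C(C)(C)C)/C(CCC#C[Si](C)(C)C)=C(\C)CCCC(C)(C)/C=C/C(=O)N1[C@H](Cc2ccccc2)COC1=O | intermediate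
14 | (4R)‑4‑benzyl‑3‑{[(1R,4aR,8aR)‑3‑[(tert‑butyldimethylsilyl)oxy]‑4a,8,8‑trimethyl‑4‑[4‑(trimethylsilyl)but‑3‑yn‑1‑yl]‑1,2,4a,5,6,7,8,8a‑octahydronaphthalen‑1‑yl]carbonyl}‑1,3‑oxazolidin‑2‑one | C[Si](C)(C)C#CCCC1=C(O[Si](C)(C)C(C)(C)C)C[C@@H](C(=O)N3[C@H](Cc4ccccc4)COC3=O)[C@@H]2C(C)(C)CCC[C@@]12C | intermediate
15 | (4R)‑4‑benzyl‑3‑{[(1R,4S,4aR,8aR)‑4a,8,8‑trimethyl‑3‑oxo‑4‑[4‑(trimethylsilyl)but‑3‑yn‑1‑yl]decahydronaphthalen‑1‑yl]carbonyl}‑1,3‑oxazolidin‑2‑one | C[Si](C)(C)C#CCC[C@@H]1C(=O)C[C@@H](C(=O)N3[C@H](Cc4ccccc4)COC3=O)[C@@H]2C(C)(C)CCC[C@@]12C | intermediate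
16 | (1R,4S,4aR,8aR)‑4a,8,8‑trimethyl‑3‑oxo‑4‑[4‑(trimethylsilyl)but‑3‑yn‑1‑yl]decahydronaphthalene‑1‑carboxylic acid | C[Si](C)(C)C#CCC[C@@H]1C(=O)C[C@@H](C(O)=O)[C@@H]2C(C)(C)CCC[C@@]12C | intermediate
17 | (1S,4aR,8aR)‑5,5,8a‑trimethyl‑1‑[4‑(trimethylsilyl)but‑3‑yn‑1‑yl]octahydronaphthalen‑2(1H)‑one | C[Si](C)(C)C#CCC[C@@H]1C(=O)CC[C@@H]2C(C)(C)CCC[C@@]12C | intermediate
18 | (1S,4aR,8aR)‑5,5,8a‑trimethyl‑1‑[4‑(trimethylsilyl)but‑3‑yn‑1‑yl]‑1,4,4a,5,6,7,8,8a‑octahydronaphthalen‑2‑yl trifluoromethanesulfonate | C[Si](C)(C)C#CCC[C@@H]1C(OS(=O)(=O)C(F)(F)F)=CC[C@@H]2C(C)(C)CCC[C@@]12C | intermediate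
19 | methyl (1S,4aR,8aR)‑5,5,8a‑trimethyl‑1‑[4‑(trimethylsilyl)but‑3‑yn‑1‑yl]‑1,4,4a,5,6,7,8,8a‑octahydronaphthalene‑2‑carboxylate | C[Si](C)(C)C#CCC[C@@H]1C(C(=O)OC)=CC[C@@H]2C(C)(C)CCC[C@@]12C | intermediate
20 | {(1S,4aR,8aR)‑5,5,8a‑trimethyl‑1‑[4‑(trimethylsilyl)but‑3‑yn‑1‑yl]‑1,4,4a,5,6,7,8,8a‑octahydronaphthalen‑2‑yl}methanol | C[Si](C)(C)C#CCC[C@@H]1C(CO)=CC[C@@H]2C(C)(C)CCC[C@@]12C | intermediate
21 | tert‑butyl({(1S,4aR,8aR)‑5,5,8a‑trimethyl‑1‑[4‑(trimethylsilyl)but‑3‑yn‑1‑yl]‑1,4,4a,5,6,7,8,8a‑octahydronaphthalen‑2‑yl}methoxy)dimethylsilane | C[Si](C)(C)C#CCC[C@@H]1C(CO[Si](C)(C)C(C)(C)C)=CC[C@@H]2C(C)(C)CCC[C@@]12C | intermediate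
22 | {[(1S,4aR,8aR)‑1‑(but‑3‑yn‑1‑yl)‑5,5,8a‑trimethyl‑1,4,4a,5,6,7,8,8a‑octahydronaphthalen‑2‑yl]methoxy}(tert‑butyl)dimethylsilane | C#CCC[C@@H]1C(CO[Si](C)(C)C(C)(C)C)=CC[C@@H]2C(C)(C)CCC[C@@]12C | intermediate
23 | {(1E)‑4‑[(1S,4aR,8aR)‑2‑{[(tert‑butyldimethylsilyl)oxy]methyl}‑5,5,8a‑trimethyl‑1,4,4a,5,6,7,8,8a‑octahydronaphthalen‑1‑yl]‑2‑methylbut‑1‑en‑1‑yl}dimethylalumane | C[Al](C)/C=C(\C)CC[C@@H]1C(CO[Si](C)(C)C(C)(C)C)=CC[C@@H]2C(C)(C)CCC[C@@]12C | intermediate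
24 | lithium butyl{(1E)‑4‑[(1S,4aR,8aR)‑2‑{[(tert‑butyldimethylsilyl)oxy]methyl}‑5,5,8a‑trimethyl‑1,4,4a,5,6,7,8,8a‑octahydronaphthalen‑1‑yl]‑2‑methylbut‑1‑en‑1‑yl}dimethylaluminate | [Li+].CCCC[Al-](C)(C)/C=C(\C)CC[C@@H]1C(CO[Si](C)(C)C(C)(C)C)=CC[C@@H]2C(C)(C)CCC[C@@]12C | intermediate
25 | (2E)‑5‑[(1S,4aR,8aR)‑2‑{[(tert‑butyldimethylsilyl)oxy]methyl}‑5,5,8a‑trimethyl‑1,4,4a,5,6,7,8,8a‑octahydronaphthalen‑1‑yl]‑3‑methylpent‑2‑en‑1‑ol | C/C(=C\CO)CC[C@@H]1C(CO[Si](C)(C)C(C)(C)C)=CC[C@@H]2C(C)(C)CCC[C@@]12C | intermediate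
26 | 16‑bromohexadecan‑1‑ol | OCCCCCCCCCCCCCCCCBr | starting material
27 | [(16‑bromohexadecyl)oxy](tert‑butyl)dimethylsilane | CC(C)(C)[Si](C)(C)OCCCCCCCCCCCCCCCCBr | intermediate
28 | 16‑bromohexadecanoic acid | OC(=O)CCCCCCCCCCCCCCCBr | starting material
29 | {16‑[(tert‑butyldimethylsilyl)oxy]hexadecyl}magnesium bromide | CC(C)(C)[Si](C)(C)OCCCCCCCCCCCCCCCC[Mg]Br | intermediate
30 | chloromagnesium 16‑bromohexadecanoate | Cl[Mg]OC(=O)CCCCCCCCCCCCCCCBr | intermediate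
31 | 32‑[(tert‑butyldimethylsilyl)oxy]dotriacontanoic acid | OC(=O)CCCCCCCCCCCCCCCCCCCCCCCCCCCCCCCO[Si](C)(C)C(C)(C)C | intermediate
32 | (2E)‑5‑[(1S,4aR,8aR)‑2‑{[(tert‑butyldimethylsilyl)oxy]methyl}‑5,5,8a‑trimethyl‑1,4,4a,5,6,7,8,8a‑octahydronaphthalen‑1‑yl]‑3‑methylpent‑2‑en‑1‑yl 32‑[(tert‑butyldimethylsilyl)oxy]dotriacontanoate | C/C(=C\COC(=O)CCCCCCCCCCCCCCCCCCCCCCCCCCCCCCCO[Si](C)(C)C(C)(C)C)CC[C@@H]1C(CO[Si](C)(C)C(C)(C)C)=CC[C@@H]2C(C)(C)CCC[C@@]12C | intermediate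
33 | (2E)‑5‑[(1S,4aR,8aR)‑2‑(hydroxymethyl)‑5,5,8a‑trimethyl‑1,4,4a,5,6,7,8,8a‑octahydronaphthalen‑1‑yl]‑3‑methylpent‑2‑en‑1‑yl 32‑hydroxydotriacontanoate | C/C(=C\COC(=O)CCCCCCCCCCCCCCCCCCCCCCCCCCCCCCCO)CC[C@@H]1C(CO)=CC[C@@H]2C(C)(C)CCC[C@@]12C | target

**Step count and risks**
Total step count: 19. Longest linear sequence: 15 steps (steps 1, 2, 5–15, 18, 19, from pentane‑2,4‑dione).

Step 7 is the most likely to fail. The cycloaddition has to join a fully substituted diene terminus (C10) to a neopentyl‑type β‑carbon (C5) against the polarisation imposed by the silyloxy group. The chloroaluminium Lewis acid may therefore strip the silyl group or trigger ene and oligomerisation pathways before ring closure, and endo or facial selectivity may erode at the higher temperature a slow reaction would need. The fallback moves stereocontrol from the auxiliary to a milder, two‑point‑binding chiral Lewis acid that tolerates silyl enol ethers; it sets out from 7 and comes back at 16. Acid 7 would be coupled through 9 with oxazolidin‑2‑one to the achiral imide 3‑[(2E)‑4,4‑dimethylhepta‑2,6‑dienoyl]‑1,3‑oxazolidin‑2‑one F1. Hydroboration would give the B‑alkyl‑9‑borabicyclononane F2, and Suzuki–Miyaura coupling with 4 the enone 3‑{(2E,8E)‑4,4,8‑trimethyl‑10‑oxo‑9‑[4‑(trimethylsilyl)but‑3‑yn‑1‑yl]undeca‑2,8‑dienoyl}‑1,3‑oxazolidin‑2‑one F3. TBSOTf/Et3N would give the silyl dienol ether F4. The catalyst [Cu((S,S)‑t‑Bu‑box)](SbF6)2 (divalent copper, 10 mol%, CH2Cl2, 23 °C), whose square‑planar complex should expose the same enoyl face as the (4R)‑benzyl auxiliary, would then effect an enantioselective intramolecular Diels–Alder reaction to the silyl enol ether cycloadduct F5. Dilute HCl would hydrolyse F5 to the keto imide F6, and LiOH/H2O2 would return keto acid 16.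

Step 5 is the second risk. The vinylogous acyl triflate may be hydrolysed back to the diketone, and the imide attacked, under the basic aqueous coupling conditions, while transmetallation to the hindered tetrasubstituted alkenylpalladium is slow; the enoyl imide may also be reduced during hydroboration. The fallback couples first on a base‑stable ester and attaches the auxiliary last; it sets out from 7 and comes back at 12. Acid 7 would be converted with Boc2O/DMAP/t‑BuOH into tert‑butyl (2E)‑4,4‑dimethylhepta‑2,6‑dienoate F7 and hydroborated to the B‑alkyl‑9‑borabicyclononane F8. Coupling with 4 under forcing conditions (PdCl2(dppf), K3PO4, DMF/H2O, 60 °C) would give tert‑butyl (2E,8E)‑4,4,8‑trimethyl‑10‑oxo‑9‑[4‑(trimethylsilyl)but‑3‑yn‑1‑yl]undeca‑2,8‑dienoate F9. CF3CO2H would release (2E,8E)‑4,4,8‑trimethyl‑10‑oxo‑9‑[4‑(trimethylsilyl)but‑3‑yn‑1‑yl]undeca‑2,8‑dienoic acid F10, and t‑BuCOCl/Et3N, then 8 and LiCl, would lead through the mixed pivalic anhydride F11 to 12.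

Step 15 is the third risk. On the late intermediate the carbometallation may stall or the alkenylmetal may be protonated before capture by formaldehyde, and the allylic silyl ether may be lost to the Lewis‑acidic aluminium reagent. The fallback replaces carbometallation by carbonyl olefination; it sets out from 22 and comes back at 25. Hydration of the alkyne with Ph3PAuNTf2 (monovalent gold, 2 mol%) in dioxane/H2O would give 4‑[(1S,4aR,8aR)‑2‑{[(tert‑butyldimethylsilyl)oxy]methyl}‑5,5,8a‑trimethyl‑1,4,4a,5,6,7,8,8a‑octahydronaphthalen‑1‑yl]butan‑2‑one F12. Horner–Wadsworth–Emmons olefination (triethyl phosphonoacetate, NaH, THF) would give ethyl (2E)‑5‑[(1S,4aR,8aR)‑2‑{[(tert‑butyldimethylsilyl)oxy]methyl}‑5,5,8a‑trimethyl‑1,4,4a,5,6,7,8,8a‑octahydronaphthalen‑1‑yl]‑3‑methylpent‑2‑enoate F13, with the (Z)‑isomer removed by chromatography. Reduction with i‑Bu2AlH would return 25.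

**Further compounds**
F1 | step 7 | 3‑[(2E)‑4,4‑dimethylhepta‑2,6‑dienoyl]‑1,3‑oxazolidin‑2‑one | C=CCC(C)(C)/C=C/C(=O)N1CCOC1=O
F2 | step 7 | 3‑[(2E)‑7‑(9‑borabicyclo[3.3.1]nonan‑9‑yl)‑4,4‑dimethylhept‑2‑enoyl]‑1,3‑oxazolidin‑2‑one | O=C(/C=C/C(C)(C)CCCB1C2CCCC1CCC2)N1CCOC1=O
F3 | step 7 | 3‑{(2E,8E)‑4,4,8‑trimethyl‑10‑oxo‑9‑[4‑(trimethylsilyl)but‑3‑yn‑1‑yl]undeca‑2,8‑dienoyl}‑1,3‑oxazolidin‑2‑one | CC(=O)/C(CCC#C[Si](C)(C)C)=C(\C)CCCC(C)(C)/C=C/C(=O)N1CCOC1=O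
F4 | step 7 | 3‑{(2E,8E)‑10‑[(tert‑butyldimethylsilyl)oxy]‑4,4,8‑trimethyl‑9‑[4‑(trimethylsilyl)but‑3‑yn‑1‑yl]undeca‑2,8,10‑trienoyl}‑1,3‑oxazolidin‑2‑one | C=C(O[Si](C)(C)C(C)(C)C)/C(CCC#C[Si](C)(C)C)=C(\C)CCCC(C)(C)/C=C/C(=O)N1CCOC1=O
F5 | step 7 | 3‑{[(1R,4aR,8aR)‑3‑[(tert‑butyldimethylsilyl)oxy]‑4a,8,8‑trimethyl‑4‑[4‑(trimethylsilyl)but‑3‑yn‑1‑yl]‑1,2,4a,5,6,7,8,8a‑octahydronaphthalen‑1‑yl]carbonyl}‑1,3‑oxazolidin‑2‑one | C[Si](C)(C)C#CCCC1=C(O[Si](C)(C)C(C)(C)C)C[C@@H](C(=O)N3CCOC3=O)[C@@H]2C(C)(C)CCC[C@@]12C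
F6 | step 7 | 3‑{[(1R,4S,4aR,8aR)‑4a,8,8‑trimethyl‑3‑oxo‑4‑[4‑(trimethylsilyl)but‑3‑yn‑1‑yl]decahydronaphthalen‑1‑yl]carbonyl}‑1,3‑oxazolidin‑2‑one | C[Si](C)(C)C#CCC[C@@H]1C(=O)C[C@@H](C(=O)N3CCOC3=O)[C@@H]2C(C)(C)CCC[C@@]12C
F7 | step 5 | tert‑butyl (2E)‑4,4‑dimethylhepta‑2,6‑dienoate | C=CCC(C)(C)/C=C/C(=O)OC(C)(C)C
F8 | step 5 | tert‑butyl (2E)‑7‑(9‑borabicyclo[3.3.1]nonan‑9‑yl)‑4,4‑dimethylhept‑2‑enoate | CC(C)(C)OC(=O)/C=C/C(C)(C)CCCB1C2CCCC1CCC2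
F9 | step 5 | tert‑butyl (2E,8E)‑4,4,8‑trimethyl‑10‑oxo‑9‑[4‑(trimethylsilyl)but‑3‑yn‑1‑yl]undeca‑2,8‑dienoate | CC(=O)/C(CCC#C[Si](C)(C)C)=C(\C)CCCC(C)(C)/C=C/C(=O)OC(C)(C)C
F10 | step 5 | (2E,8E)‑4,4,8‑trimethyl‑10‑oxo‑9‑[4‑(trimethylsilyl)but‑3‑yn‑1‑yl]undeca‑2,8‑dienoic acid | CC(=O)/C(CCC#C[Si](C)(C)C)=C(\C)CCCC(C)(C)/C=C/C(O)=O
F11 | step 5 | (2E,8E)‑4,4,8‑trimethyl‑10‑oxo‑9‑[4‑(trimethylsilyl)but‑3‑yn‑1‑yl]undeca‑2,8‑dienoic 2,2‑dimethylpropanoic anhydride | CC(=O)/C(CCC#C[Si](C)(C)C)=C(\C)CCCC(C)(C)/C=C/C(=O)OC(=O)C(C)(C)C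
F12 | step 15 | 4‑[(1S,4aR,8aR)‑2‑{[(tert‑butyldimethylsilyl)oxy]methyl}‑5,5,8a‑trimethyl‑1,4,4a,5,6,7,8,8a‑octahydronaphthalen‑1‑yl]butan‑2‑one | CC(=O)CC[C@@H]1C(CO[Si](C)(C)C(C)(C)C)=CC[C@@H]2C(C)(C)CCC[C@@]12C
F13 | step 15 | ethyl (2E)‑5‑[(1S,4aR,8aR)‑2‑{[(tert‑butyldimethylsilyl)oxy]methyl}‑5,5,8a‑trimethyl‑1,4,4a,5,6,7,8,8a‑octahydronaphthalen‑1‑yl]‑3‑methylpent‑2‑enoate | CCOC(=O)/C=C(\C)CC[C@@H]1C(CO[Si](C)(C)C(C)(C)C)=CC[C@@H]2C(C)(C)CCC[C@@]12C
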